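Assumption: compounds 1, 2 and 7 are taken as catalogue compounds; short-lived species at the electrode and in the palladium cycle are described in words and carry no number.

## Structural features

The target 8 is a neoflavone: a 2H-chromen-2-one whose benzo ring A (C4a, C5 to C8, C8a) is fused to the pyranone ring (O1, C2, C3, C4), with ring B, a 3-hydroxy-4-methoxyphenyl group, joined at C4 through the C4–C1' bond. There is no stereocentre, but C4 is crowded, because ring B stands peri to the 5-methoxy group and is twisted out of the coumarin plane. Ring A carries oxygen on four of its six carbons in a 1,2,3,5 pattern: O1 at C8a ends the contiguous C8a/C8/C7 triad, the 5-methoxy group is isolated, and C6 is the only ring A carbon with a hydrogen. The groups needing care are the free 3'-phenol (acidic, easily oxidised), the two electron-rich rings (over-oxidation, strong acid), the lactone (opened by hydroxide) and the four methyl ethers (strong Lewis acids). The real difficulty is the C8a–O1 bond: the standard coumarin syntheses buy it as 2,3,5-trimethoxyphenol or an ortho-hydroxy ketone of the same pattern, neither a common catalogue compound, and C8a (ortho to one methoxy group, meta to two) is not where an electrophile attacks the parent trimethoxyarene. The key step exploits three facts: ring A without O1 is the 2,4,5-trimethoxyphenyl group of a cheap aldehyde; its C8a–H is the only hydrogen-bearing ring carbon within six-ring reach of a carboxyl group held on a (Z)-C3=C4 chain at C4a; and this ring is the most easily oxidised π system of such a precursor. The last step uses a second feature: C4 of the unsubstituted pyranone ring is the β-carbon of an enoate and accepts an aryl group directly at its C–H bond.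

## Logic of the disconnections

**8 to 6 and 7.** The C4–C1' bond is cut at the level of C4–H, not of a C4 halide or sulfonate. It is the only bond between the two aromatic halves, and cutting it removes ring B together with the free phenol. The gain is that ring B arrives unprotected in the last step, so no protecting group is needed anywhere. The forward step must deliver the aryl group of 7 to C4 and not C3, must end in loss of hydride from the C3 palladium enolate and not in protonation, and must tolerate the peri 5-methoxy group and the free phenol.

**6 to 5 (key disconnection).** The O1–C8a bond is cut, which opens the pyranone ring and removes the fourth oxygen from ring A. This is the oxygen that makes ring A hard to buy, and in 5 the carboxyl oxygen that becomes O1 is already held beside C8a–H by the (Z) double bond. The gain is large: a bicyclic, tetraoxygenated heteroaromatic becomes an open-chain acid with one ring, three methoxy groups and one defined double bond. In one sentence, the route is the anodic joining of the carboxyl oxygen of 5 to ring carbon C8a. The forward step must remove two electrons and two protons and form the C–O bond only at the hydrogen-bearing ortho carbon, against ipso capture, loss of methyl groups and over-oxidation, with the (Z) geometry kept until the ring is closed.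

**5 to 3 through 4.** The O–ethyl bond of the ester is cut, a functional group interchange. The (Z) alkene is most reliably made as an ester. There is no skeletal gain; the cut only links to a (Z)-selective olefination. The forward step must hydrolyse the ester without (Z) to (E) isomerisation.

**3 to 1 and 2.** The C3=C4 double bond (coumarin numbering) is cut. This leaves two catalogue compounds, and in 1 the carbon substituent already sits at the future C4a of a ring with the correct three methoxy groups. The forward step must give the (Z) alkene under kinetic control.

## Other disconnections considered

**Alternative 1:** Pechmann condensation, the first route that comes to mind.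
- Cut: O1–C2 and C4–C4a.
- Forward key step: acid-promoted condensation of 2,3,5-trimethoxyphenol A1 with ethyl 3-(3-hydroxy-4-methoxyphenyl)-3-oxopropanoate A2 to give 8.
- Why the chosen plan is preferred:
  - A1 is not a common catalogue phenol, and its synthesis would contain the same C–O bond problem that the key step solves.
  - A1 has two nucleophilic carbons. Attack through C4 (para to the hydroxyl group, between two methoxy groups) gives an adduct that cannot lactonise.
  - The ketone of A2 is deactivated by its para methoxy group, so chromone formation (Simonis mode) can compete.
  - Hot strong acid is a poor match for two electron-rich rings and a free phenol.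

**Alternative 2:** Suzuki coupling at C4.
- Cut: C4–C1' at the level of a C4 electrophile.
- Forward key step: 1-(2-hydroxy-3,4,6-trimethoxyphenyl)ethan-1-one A3 is condensed with diethyl carbonate to 4-hydroxy-5,7,8-trimethoxy-2H-chromen-2-one A4; this is converted to 5,7,8-trimethoxy-2-oxo-2H-chromen-4-yl trifluoromethanesulfonate A5, which is coupled with 7 under zerovalent palladium catalysis (for example Pd(PPh3)4).
- Why the chosen plan is preferred:
  - It forms the same bond as step 4 but spends two extra steps on activating C4.
  - The ring A oxygen problem is only moved into the scarce ketone A3.
  - The sulfonate at the hindered C4 can hydrolyse back to A4 under the aqueous base of the coupling.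

**Alternative 3:** one-carbon insertion with CO2.
- Cut: C2–C3 and C2–O1, so that the pyranone ring closes at a carbon–carbon bond and C2 comes from CO2.
- Forward key step: Pd(OAc)2-catalysed, phenoxide-directed alkenyl C–H carboxylation of 2-[1-(3-hydroxy-4-methoxyphenyl)ethenyl]-3,5,6-trimethoxyphenol A6 with CO2, followed by lactonisation to 8.
- Why the chosen plan is preferred:
  - The closure is regiochemically unambiguous, but A6 needs addition of a protected ring B aryl-metal to A3, which is di-ortho-substituted, enolisable and present as its phenoxide.
  - It then needs dehydration, plus a protecting group for the ring B phenol and its removal.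
  - The ring A oxygen is again bought with A3, and the sequence is longer than four steps.

Key step: step 3

## Route

**Step 1**
Reactants: 1 2,4,5-trimethoxybenzaldehyde; 2 ethyl 2-[bis(2-methylphenoxy)phosphoryl]acetate
Product: 3 ethyl (Z)-3-(2,4,5-trimethoxyphenyl)prop-2-enoate
Conditions: NaH, THF, −78 °C to 0 °C
Reagents that add atoms: none
Why: Horner–Wadsworth–Emmons olefination in its (Z)-selective diaryl phosphonoacetate variant; the electron-poor aryloxy groups on phosphorus make elimination from the first-formed syn adduct faster than its equilibration, so the (Z) alkene should form under kinetic control. This sets the double-bond geometry the key step needs; no stereocentre is formed.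

**Step 2**
Reactants: 3 ethyl (Z)-3-(2,4,5-trimethoxyphenyl)prop-2-enoate
Product: 5 (Z)-3-(2,4,5-trimethoxyphenyl)prop-2-enoic acid, via lithium carboxylate 4 (not isolated)
Conditions: LiOH·H2O, THF/MeOH/H2O, rt, dark; then 1 M HCl, 0 °C
Reagents that add atoms: lithium hydroxide, [Li+].[OH-]
Why: Ester saponification by acyl–oxygen cleavage; hydroxide should not add in conjugate fashion to this electron-rich cinnamate, and exclusion of light and heat should keep the (Z) geometry. Cold acidification of 4 releases 5.

**Step 3**
Reactants: 5 (Z)-3-(2,4,5-trimethoxyphenyl)prop-2-enoic acid
Product: 6 5,7,8-trimethoxy-2H-chromen-2-one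
Conditions: undivided cell, graphite anode, Pt cathode, constant current (about 2.2 F/mol), nBu4NBF4, 2,6-lutidine, dry MeCN/HFIP (1,1,1,3,3,3-hexafluoropropan-2-ol), rt, dilute
Reagents that add atoms: none
Why: Proposed new method: anodic dehydrogenative lactonisation of a (Z)-3-arylacrylic acid onto an aryl C–H bond; the closest known reaction types are the anodic C–H lactonisation of biaryl-2-carboxylic acids to benzo[c]chromen-6-ones and the photocatalytic one-electron oxidative cyclisation of cinnamic acids to coumarins. The trimethoxyphenyl-alkene π system is the most easily oxidised site of 5 (a 1,2,4-trimethoxybenzene is oxidised well before a carboxylate or the solvent), so the anode should generate the arene radical cation, which the (Z)-held carboxylate captures intramolecularly. The pyranone ring closes in a 6-endo-trig mode at aryl C6 (the future C8a), the only hydrogen-bearing ring carbon within reach; a second electron transfer and loss of the C6 proton restore aromaticity, and the two protons are reduced to H2 at the cathode, so no chemical oxidant is needed. The competing 5-exo-trig capture at the ipso carbon (favoured electronically by the 2- and 4-methoxy groups) and capture at the methoxy-bearing ortho carbon give adducts that cannot aromatise by proton loss; because carboxylate is a good leaving group they should revert or pass on by 1,2-acyloxy shift to C6, as is generally proposed for para-methoxy biaryl acids. The selectivity needed is therefore C6–O bond formation over demethylative dearomatisation to a spirodienone, and the dry, non-nucleophilic fluoroalcohol medium, which stabilises radical cations and offers no nucleophile to take a methyl group, is chosen to secure it. The (Z) geometry from step 1 is essential, since the (E) acid cannot reach the ring. The product 6 carries a conjugated lactone on ring A and should be harder to oxidise than 5, which guards against over-oxidation; no stereocentre is formed.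

**Step 4**
Reactants: 6 5,7,8-trimethoxy-2H-chromen-2-one; 7 (3-hydroxy-4-methoxyphenyl)boronic acid
Product: 8 4-(3-hydroxy-4-methoxyphenyl)-5,7,8-trimethoxy-2H-chromen-2-one (3'-hydroxy-5,7,8,4'-tetramethoxy-4-phenylcoumarin)
Conditions: Pd(OAc)2 (10 mol %), 1,10-phenanthroline, O2 (1 atm), DMF, 80 °C
Reagents that add atoms: none
Why: Oxidative Heck arylation of a coumarin with an arylboronic acid: transmetalation of 7 to divalent palladium, then syn insertion of C3=C4 with the aryl group going to the electrophilic β-carbon C4 and palladium to C3. Epimerisation through the oxygen-bound enolate allows syn β-hydride elimination of H4, and O2 returns zerovalent palladium to the divalent state; the regiochemistry follows the enoate polarisation, and no protecting group is needed if the phenol is tolerated.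

## Compound list

1 | 2,4,5-trimethoxybenzaldehyde | COc1cc(OC)c(OC)cc1C=O | starting material
2 | ethyl 2-[bis(2-methylphenoxy)phosphoryl]acetate | CCOC(=O)CP(=O)(Oc1ccccc1C)Oc1ccccc1C | starting material
3 | ethyl (Z)-3-(2,4,5-trimethoxyphenyl)prop-2-enoate | CCOC(=O)/C=C\c1cc(OC)c(OC)cc1OC | intermediate
4 | lithium (Z)-3-(2,4,5-trimethoxyphenyl)prop-2-enoate | [Li+].[O-]C(=O)/C=C\c1cc(OC)c(OC)cc1OC | intermediate (not isolated)
5 | (Z)-3-(2,4,5-trimethoxyphenyl)prop-2-enoic acid | OC(=O)/C=C\c1cc(OC)c(OC)cc1OC | intermediate
6 | 5,7,8-trimethoxy-2H-chromen-2-one | COc1cc(OC)c2ccc(=O)oc2c1OC | intermediate
7 | (3-hydroxy-4-methoxyphenyl)boronic acid | COc1ccc(cc1O)B(O)O | starting material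
8 | 4-(3-hydroxy-4-methoxyphenyl)-5,7,8-trimethoxy-2H-chromen-2-one | COc1ccc(-c2cc(=O)oc3c(OC)c(OC)cc(OC)c23)cc1O | target

## Step count and least certain steps

Total step count: 4. Longest linear sequence: 4 steps (1 to 3 to 5 to 6 to 8).

**Step 3 (key step, proposed new method).**
- What may go wrong: capture of the radical cation at the ipso carbon followed by loss of a methyl group, which dearomatises ring A instead of closing the pyranone ring. Rotation about the weakened double bond in the radical cation could also put the carboxylate out of reach, and radical cations could dimerise if the solution is too concentrated.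
- Fallback (known chemistry, C8a–O bond made first under carbonyl direction): it sets out from 1 and returns at 6. Pd(OAc)2-catalysed ortho C–H hydroxylation of 1 through a transient imine directing group (an anthranilic acid as catalytic amine, an N-fluoropyridinium salt as oxidant, p-toluenesulfonic acid as oxygen source) should give 2-hydroxy-3,4,6-trimethoxybenzaldehyde F1, since C6 is the only free position ortho to the formyl group. Wittig olefination of F1 with ethyl (triphenylphosphoranylidene)acetate in hot N,N-diethylaniline should give ethyl (E)-3-(2-hydroxy-3,4,6-trimethoxyphenyl)prop-2-enoate F2, which should isomerise and lactonise in the same pot to 6 with loss of ethanol.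

**Step 4.**
- What may go wrong: slow insertion at the peri-hindered C4, leaving time for homocoupling, protodeboronation or oxidation of the phenolic boronic acid. The palladium enolate may also be protonated instead of undergoing β-hydride elimination, which would stop at the dihydrocoumarin.
- Fallback (conjugate addition, then dehydrogenation): it sets out from 6 and 7 and returns at 8. Addition of 7 to 6 with [Rh(cod)OH]2, a monovalent rhodium catalyst, in aqueous dioxane should give racemic 4-(3-hydroxy-4-methoxyphenyl)-5,7,8-trimethoxy-3,4-dihydro-2H-chromen-2-one F3. Dehydrogenation of F3 with DDQ in hot dioxane, by hydride abstraction from the doubly benzylic C4–H, should give 8.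

**Step 1.**
- What may go wrong: erosion of (Z) selectivity, because the electron-rich, ortho-substituted aldehyde reacts slowly and the adducts may equilibrate before elimination; the two isomers may also be hard to separate.
- Fallback (thermodynamic alkene, then contra-thermodynamic isomerisation): it sets out from 1 and returns at 5, bypassing steps 1 and 2. Knoevenagel–Doebner condensation of 1 with malonic acid (pyridine, piperidine, heat) should give (E)-3-(2,4,5-trimethoxyphenyl)prop-2-enoic acid F4 with loss of CO2. Photoisomerisation of F4 (UV light or a triplet sensitiser) should give a photostationary mixture from which 5 is separated and F4 recycled.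

## Further compounds

F1 | step 3 | 2-hydroxy-3,4,6-trimethoxybenzaldehyde | COc1cc(OC)c(OC)c(O)c1C=O
F2 | step 3 | ethyl (E)-3-(2-hydroxy-3,4,6-trimethoxyphenyl)prop-2-enoate | CCOC(=O)/C=C/c1c(O)c(OC)c(OC)cc1OC
F3 | step 4 | racemic 4-(3-hydroxy-4-methoxyphenyl)-5,7,8-trimethoxy-3,4-dihydro-2H-chromen-2-one | COc1ccc(cc1O)C1CC(=O)Oc2c(OC)c(OC)cc(OC)c12
F4 | step 1 | (E)-3-(2,4,5-trimethoxyphenyl)prop-2-enoic acid | COc1cc(OC)c(OC)cc1/C=C/C(=O)O
A1 | alternative 1 | 2,3,5-trimethoxyphenol | COc1cc(O)c(OC)c(OC)c1
A2 | alternative 1 | ethyl 3-(3-hydroxy-4-methoxyphenyl)-3-oxopropanoate | CCOC(=O)CC(=O)c1ccc(OC)c(O)c1
A3 | alternative 2 | 1-(2-hydroxy-3,4,6-trimethoxyphenyl)ethan-1-one | CC(=O)c1c(O)c(OC)c(OC)cc1OC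
A4 | alternative 2 | 4-hydroxy-5,7,8-trimethoxy-2H-chromen-2-one | COc1cc(OC)c2c(O)cc(=O)oc2c1OC
A5 | alternative 2 | 5,7,8-trimethoxy-2-oxo-2H-chromen-4-yl trifluoromethanesulfonate | COc1cc(OC)c2c(OS(=O)(=O)C(F)(F)F)cc(=O)oc2c1OC
A6 | alternative 3 | 2-[1-(3-hydroxy-4-methoxyphenyl)ethenyl]-3,5,6-trimethoxyphenol | C=C(c1ccc(OC)c(O)c1)c1c(O)c(OC)c(OC)cc1OC
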